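**Plan**

- Numbering the tetrahydrofuran O1, C2 (aryl cis to the C3 CH2OH), C3, C4, C5: the retrosynthesis returns the C3 CH2OH to a vinyl group and the free OH groups to pivalates, cuts the ring at O1–C2 and C2–C3, then removes a silicon tether and cuts C4–C5.
- The ring cut is possible because C2 lies between O1 and C3 at the aldehyde oxidation level: it is the carbonyl carbon of an aryl aldehyde, O1 is the C5 oxygen, and C3 is the γ-carbon of an allylsilane whose other two carbons remain as the vinyl group.
- Forward: syringaldehyde pivalate (used twice) → anti 2-vinyl-1,3-diol (C4–C5 bond) → primary pivalate → allylsilyl ether → seven-membered (Z)-allylsiloxane by ring-closing metathesis → tetrahydrofuran (the only ring, closed in the key step) → ozonolysis/reduction → removal of the pivalates.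
- Stereochemistry: C5 and C4 (absolute and anti) come from the chiral catalyst made from [Ir(cod)Cl]2 and (R)-SEGPHOS; C2 and C3 are set in the ring closure by the E-oxocarbenium ion, the pseudo-equatorial C5 aryl group and the allylic strain of the Z-alkene.

Key step: step 6

Assumption: by analogy with the parent carbonyl allylation, the catalyst from [Ir(cod)Cl]2 and (R)-SEGPHOS is taken to add to the re face of aldehyde 3 (1R carbinol); the first batch would be checked through its MTPA esters and the antipodal ligand used if the sense were opposite.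

**Step 1**
Reactants: 1 syringaldehyde; 2 pivaloyl chloride
Product: 3 4-formyl-2,6-dimethoxyphenyl pivalate
Conditions: PivCl, Et3N, DMAP (cat.), CH2Cl2, 0 °C to rt
Reagents that add atoms: pivaloyl chloride (2), CC(C)(C)C(=O)Cl
Why: DMAP-catalysed O-acylation of the phenol (esterification) should be clean because the aldehyde is inert to the acid chloride, and the ester makes the ring less electron-rich for the later Lewis-acid and ozone steps.

**Step 2**
Reactants: 3 4-formyl-2,6-dimethoxyphenyl pivalate; 4 4-vinyl-1,3-dioxolan-2-one (racemic)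
Product: 5 4-[(1R,2S)-1-hydroxy-2-(hydroxymethyl)but-3-en-1-yl]-2,6-dimethoxyphenyl pivalate (anti diol)
Conditions: [Ir(cod)Cl]2 (cat.), (R)-SEGPHOS, 4-cyano-3-nitrobenzoic acid (cat.), K3PO4 (cat.), i-PrOH (2 equiv), THF, 60–90 °C
Reagents that add atoms: none
Why: In this iridium-catalysed transfer-hydrogenative carbonyl (hydroxymethyl)allylation the catalyst made from [Ir(cod)Cl]2, (R)-SEGPHOS and the nitrobenzoic acid ionises and decarboxylates 4 to a (hydroxymethyl)allyl–iridium species (isopropanol is the terminal reductant), whose (E)-σ-allyl form adds to the aldehyde through a closed chair transition state, so that C1 and C2 are set anti by the chair and their absolute configuration by the ligand-controlled choice of the re face of 3.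

**Step 3**
Reactants: 5 anti diol; 2 pivaloyl chloride
Product: 6 (2S,3R)-3-[3,5-dimethoxy-4-(pivaloyloxy)phenyl]-3-hydroxy-2-vinylpropyl pivalate
Conditions: PivCl (1.1 equiv), pyridine, CH2Cl2, −20 to 0 °C
Reagents that add atoms: pivaloyl chloride (2), CC(C)(C)C(=O)Cl
Why: Sterically differentiated acylation with a bulky acid chloride should take the primary hydroxyl well before the hindered secondary benzylic one, which stays free as the future ring oxygen.

**Step 4**
Reactants: 6 hydroxy pivalate; 7 allyl(chloro)dimethylsilane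
Product: 8 (2S,3R)-3-[allyl(dimethyl)silyloxy]-3-[3,5-dimethoxy-4-(pivaloyloxy)phenyl]-2-vinylpropyl pivalate
Conditions: 7, Et3N, DMAP (cat.), CH2Cl2, 0 °C to rt
Reagents that add atoms: allyl(chloro)dimethylsilane (7), C=CC[Si](C)(C)Cl
Why: Standard silyl ether formation at the only free hydroxyl places the allylsilane unit on the oxygen that becomes O1 and creates no stereocentre.

**Step 5**
Reactants: 8 allylsilyl ether
Product: 9 (4Z,6S,7R)-7-[3,5-dimethoxy-4-(pivaloyloxy)phenyl]-2,2-dimethyl-6-(pivaloyloxymethyl)-1-oxa-2-silacyclohept-4-ene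
Conditions: (H2IMes)(PCy3)Cl2Ru=CHPh (second-generation Grubbs catalyst, 5 mol %), CH2Cl2 (0.01 M), 40 °C
Reagents that add atoms: none
Why: Ring-closing olefin metathesis of the two terminal alkenes with loss of ethene; the seven-membered ring can only hold a Z-alkene, which fixes the allylsilane geometry, and neither stereocentre is touched.

**Step 6**
Reactants: 9 cyclic (Z)-allylsiloxane; 3 4-formyl-2,6-dimethoxyphenyl pivalate
Product: 11 (2S,3R,4S,5R)-2,5-bis[3,5-dimethoxy-4-(pivaloyloxy)phenyl]-4-(pivaloyloxymethyl)-3-vinyltetrahydrofuran, via oxocarbenium triflate 10 (not isolated)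
Conditions: 3 (1.2 equiv), Me3SiOTf (1.1 equiv), CH2Cl2, −78 °C; aq. NaHCO3 quench
Reagents that add atoms: none
Why: Me3SiOTf activates aldehyde 3 toward attack by the siloxane oxygen, the Si–O bond is exchanged for a Si–O–SiMe3 link and the (E)-oxocarbenium ion 10 results, whose carbon is captured by the γ-carbon (C3) of the allylsilane with loss of the silyl group; the closest known reaction type is the Lewis-acid condensation of cyclic allylsiloxanes or 5-silylpent-3-en-1-ols with aldehydes to 3-vinyltetrahydrofurans (intramolecular Hosomi–Sakurai capture of an oxocarbenium ion). The tetrahydrofuran closes in a 5-endo-trig mode with respect to the C=O+ bond, the nucleophilic alkene lying exocyclic to the new ring. C2 is controlled by the E geometry of the oxocarbenium ion together with the pseudo-equatorial C5 aryl group (anti to C2 across O1), which places the two aryl groups cis. C3 is controlled by the allylic 1,3-strain of the Z-alkene, which keeps C4–H and not the CH2OPiv group next to the silylmethyl-bearing alkene carbon, so the vinyl group ends up trans to CH2OPiv; with the C4 and C5 substituents pseudo-equatorial this is the synclinal alignment of C=C and C=O+ (silylmethyl over O1), which puts the vinyl group cis to the C2 aryl group. The step needs 2,5-cis and 3,4-trans at once; the competing pseudo-diaxial, antiperiplanar envelope would give the C2 epimer and is disfavoured by the axial C5 aryl group, while the acyloxy-substituted aryl rings keep both benzylic C–O bonds from ionising.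

**Step 7**
Reactants: 11 3-vinyltetrahydrofuran
Product: 13 (2S,3S,4S,5R)-2,5-bis[3,5-dimethoxy-4-(pivaloyloxy)phenyl]-3-(hydroxymethyl)-4-(pivaloyloxymethyl)tetrahydrofuran, via ozonide 12 (not isolated)
Conditions: O3, CH2Cl2, −78 °C (Sudan Red 7B end point); then NaBH4, MeOH, −78 to 0 °C
Reagents that add atoms: ozone, [O-][O+]=O
Why: Ozonolysis with reductive (borohydride) work-up cleaves the only C=C bond and reduces the ozonide directly to the primary alcohol, so the epimerisable C3 aldehyde is never isolated and C3 keeps its configuration; the acyloxy-substituted aryl rings should react with ozone much more slowly than the vinyl group when addition stops at the indicator end point.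

**Step 8**
Reactants: 13 hydroxy tripivalate
Product: 14 [(2S,3S,4S,5R)-2,5-bis(4-hydroxy-3,5-dimethoxyphenyl)tetrahydrofuran-3,4-diyl]dimethanol (CNP0170897.4)
Conditions: NaOMe (excess), MeOH, rt to 50 °C, under argon; AcOH quench
Reagents that add atoms: none
Why: Base-mediated transesterification (Zemplén-type methanolysis) removes the two aryl pivalates quickly and the primary pivalate on warming; no stereocentre is adjacent to a carbonyl group, so none can epimerise.

**Compound list**

1 | syringaldehyde (4-hydroxy-3,5-dimethoxybenzaldehyde) | COc1cc(C=O)cc(OC)c1O | starting material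
2 | pivaloyl chloride | CC(C)(C)C(=O)Cl | starting material
3 | 4-formyl-2,6-dimethoxyphenyl pivalate | COc1cc(C=O)cc(OC)c1OC(=O)C(C)(C)C | intermediate
4 | 4-vinyl-1,3-dioxolan-2-one (racemic) | C=CC1COC(=O)O1 | starting material
5 | 4-[(1R,2S)-1-hydroxy-2-(hydroxymethyl)but-3-en-1-yl]-2,6-dimethoxyphenyl pivalate | O[C@@H](c1cc(OC)c(OC(=O)C(C)(C)C)c(OC)c1)[C@H](CO)C=C | intermediate
6 | (2S,3R)-3-[3,5-dimethoxy-4-(pivaloyloxy)phenyl]-3-hydroxy-2-vinylpropyl pivalate | O[C@@H](c1cc(OC)c(OC(=O)C(C)(C)C)c(OC)c1)[C@H](COC(=O)C(C)(C)C)C=C | intermediate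
7 | allyl(chloro)dimethylsilane | C=CC[Si](C)(C)Cl | starting material
8 | (2S,3R)-3-[allyl(dimethyl)silyloxy]-3-[3,5-dimethoxy-4-(pivaloyloxy)phenyl]-2-vinylpropyl pivalate | C=CC[Si](C)(C)O[C@@H](c1cc(OC)c(OC(=O)C(C)(C)C)c(OC)c1)[C@H](COC(=O)C(C)(C)C)C=C | intermediate
9 | (4Z,6S,7R)-7-[3,5-dimethoxy-4-(pivaloyloxy)phenyl]-2,2-dimethyl-6-(pivaloyloxymethyl)-1-oxa-2-silacyclohept-4-ene | O1[C@@H](c2cc(OC)c(OC(=O)C(C)(C)C)c(OC)c2)[C@H](COC(=O)C(C)(C)C)/C=C\C[Si]1(C)C | intermediate
10 | (E)-oxocarbenium triflate from 9, 3 and Me3SiOTf: aldehyde carbon doubly bonded to the former siloxane oxygen, (Z)-allyl terminus carrying SiMe2OSiMe3 (not isolated) | COc1cc(/C=[O+]/[C@@H](c2cc(OC)c(OC(=O)C(C)(C)C)c(OC)c2)[C@H](COC(=O)C(C)(C)C)/C=C\C[Si](C)(C)O[Si](C)(C)C)cc(OC)c1OC(=O)C(C)(C)C.[O-]S(=O)(=O)C(F)(F)F | intermediate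
11 | (2S,3R,4S,5R)-2,5-bis[3,5-dimethoxy-4-(pivaloyloxy)phenyl]-4-(pivaloyloxymethyl)-3-vinyltetrahydrofuran | COc1cc([C@H]2O[C@@H](c3cc(OC)c(OC(=O)C(C)(C)C)c(OC)c3)[C@H](COC(=O)C(C)(C)C)[C@H]2C=C)cc(OC)c1OC(=O)C(C)(C)C | intermediate
12 | ozonide of 11: 1,2,4-trioxolan-3-yl group on C3, configuration at the trioxolane carbon undefined (not isolated) | COc1cc([C@H]2O[C@@H](c3cc(OC)c(OC(=O)C(C)(C)C)c(OC)c3)[C@H](COC(=O)C(C)(C)C)[C@H]2C4OCOO4)cc(OC)c1OC(=O)C(C)(C)C | intermediate
13 | (2S,3S,4S,5R)-2,5-bis[3,5-dimethoxy-4-(pivaloyloxy)phenyl]-3-(hydroxymethyl)-4-(pivaloyloxymethyl)tetrahydrofuran | COc1cc([C@H]2O[C@@H](c3cc(OC)c(OC(=O)C(C)(C)C)c(OC)c3)[C@H](COC(=O)C(C)(C)C)[C@H]2CO)cc(OC)c1OC(=O)C(C)(C)C | intermediate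
14 | [(2S,3S,4S,5R)-2,5-bis(4-hydroxy-3,5-dimethoxyphenyl)tetrahydrofuran-3,4-diyl]dimethanol | COc1cc([C@H]2O[C@@H](c3cc(OC)c(O)c(OC)c3)[C@H](CO)[C@H]2CO)cc(OC)c1O | target

**Step count and risks**

Total step count: 8. Longest linear sequence: 8 steps (1 → 3 → 5 → 6 → 8 → 9 → 11 → 13 → 14); aldehyde 3 enters twice (steps 2 and 6).

Steps most likely to fail:

1. **Step 6.** The closure may leak through the pseudo-diaxial, antiperiplanar envelope, which would invert C2. Silicon transfer from the hindered secondary silyl ether may also be slow, so that the allylsilane adds to the free aldehyde intermolecularly. The fallback exchanges the roles of the two benzylic carbons, so that the cis relation is carried by the precursor and not made in the bond-forming event. It sets out from 6 and comes back at 14. A Mitsunobu reaction of 6 with chloroacetic acid (PPh3, DIAD) inverts the carbinol and gives the syn chloroacetate F1. Thiourea/NaHCO3 in ethanol then frees the syn alcohol F2 without touching the pivalates. Silylation with 7 gives the allylsilyl ether F3, and ring-closing metathesis gives the syn-configured siloxane F4. Condensation of F4 with 3 under Me3SiOTf now forms O1–C5 and C4–C5. The new C–C bond only has to form trans to both neighbours, with the carbinol aryl group pseudo-equatorial and the alkene antiperiplanar, which allylic strain and sterics both favour. This gives the regioisomeric tetrahydrofuran F5 (vinyl on C4, CH2OPiv on C3). Ozonolysis with NaBH4 work-up gives the mono-pivalate F6, and NaOMe in methanol gives 14.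

2. **Step 2.** The anti relationship may erode through E/Z isomerisation of the σ-allyl intermediate, facial control may be incomplete, or the aryl pivalate may undergo acyl transfer under the basic alcoholic conditions. The fallback sets out from 3 and comes back at 6, bypassing 5 and step 3. Cross-metathesis of allylboronic acid pinacol ester with allyl pivalate, using (H2IMes)(PCy3)Cl2Ru=CHPh, gives the (E)-γ-substituted allylboronate F7. Its addition to 3 under a BINOL-derived chiral phosphoric acid in toluene at low temperature proceeds through a closed chair transition state (E-boronate gives anti) under non-basic conditions and gives 6 directly; the acid enantiomer is chosen for re-face addition.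

3. **Step 7.** Excess ozone may oxidise the dimethoxyaryl rings, or the C3 aldehyde may be released and epimerise before it is reduced. The fallback sets out from 11 and comes back at 13. Dihydroxylation with OsO4 (cat.) and N-methylmorpholine N-oxide in aqueous acetone gives the vicinal diol F8 as a mixture at the new carbinol. Cleavage with NaIO4 in buffered aqueous THF, followed directly by NaBH4 at 0 °C, gives 13.

**Further compounds**

F1 | step 6 | (2S,3S)-3-(chloroacetoxy)-3-[3,5-dimethoxy-4-(pivaloyloxy)phenyl]-2-vinylpropyl pivalate | ClCC(=O)O[C@H](c1cc(OC)c(OC(=O)C(C)(C)C)c(OC)c1)[C@H](COC(=O)C(C)(C)C)C=C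
F2 | step 6 | (2S,3S)-3-[3,5-dimethoxy-4-(pivaloyloxy)phenyl]-3-hydroxy-2-vinylpropyl pivalate (syn) | O[C@H](c1cc(OC)c(OC(=O)C(C)(C)C)c(OC)c1)[C@H](COC(=O)C(C)(C)C)C=C
F3 | step 6 | allyl(dimethyl)silyl ether of F2 | C=CC[Si](C)(C)O[C@H](c1cc(OC)c(OC(=O)C(C)(C)C)c(OC)c1)[C@H](COC(=O)C(C)(C)C)C=C
F4 | step 6 | (4Z,6S,7S)-7-[3,5-dimethoxy-4-(pivaloyloxy)phenyl]-2,2-dimethyl-6-(pivaloyloxymethyl)-1-oxa-2-silacyclohept-4-ene | O1[C@H](c2cc(OC)c(OC(=O)C(C)(C)C)c(OC)c2)[C@H](COC(=O)C(C)(C)C)/C=C\C[Si]1(C)C
F5 | step 6 | (2S,3S,4R,5R)-2,5-bis[3,5-dimethoxy-4-(pivaloyloxy)phenyl]-3-(pivaloyloxymethyl)-4-vinyltetrahydrofuran | COc1cc([C@H]2O[C@@H](c3cc(OC)c(OC(=O)C(C)(C)C)c(OC)c3)[C@H](C=C)[C@H]2COC(=O)C(C)(C)C)cc(OC)c1OC(=O)C(C)(C)C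
F6 | step 6 | (2S,3S,4S,5R)-2,5-bis[3,5-dimethoxy-4-(pivaloyloxy)phenyl]-4-(hydroxymethyl)-3-(pivaloyloxymethyl)tetrahydrofuran | COc1cc([C@H]2O[C@@H](c3cc(OC)c(OC(=O)C(C)(C)C)c(OC)c3)[C@H](CO)[C@H]2COC(=O)C(C)(C)C)cc(OC)c1OC(=O)C(C)(C)C
F7 | step 2 | (E)-4-(4,4,5,5-tetramethyl-1,3,2-dioxaborolan-2-yl)but-2-en-1-yl pivalate | CC(C)(C)C(=O)OC/C=C/CB1OC(C)(C)C(C)(C)O1
F8 | step 7 | 1,2-diol from dihydroxylation of the vinyl group of 11 (carbinol configuration undefined) | COc1cc([C@H]2O[C@@H](c3cc(OC)c(OC(=O)C(C)(C)C)c(OC)c3)[C@H](COC(=O)C(C)(C)C)[C@H]2C(O)CO)cc(OC)c1OC(=O)C(C)(C)C
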